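## The problem

Target 28 is a depsidone. Ring A (OMe, OH, Me) and ring B are joined by an aryl ester (O6–C7) and a diaryl ether (O12), giving a seven-membered dioxepinone, and ring B is also fused to a five-membered lactone whose benzylic carbon C1 is a lactol. The numbering used here is C1 (lactol), C3 (lactone carbonyl), C4 (OH) and C5 (Me) on ring B, O6 and C7 (ester), C8 (Me), C9 (H), C10 (OMe) and C11 (OH) on ring A, and O12 (ether).

Ring B carries six different substituents in a fixed order, so the difficulty there is orientation rather than bond formation as such. The ether oxygen lies between four ortho substituents, which argues against a simple intermolecular coupling of the two rings. C1 is the only stereocentre, and nothing else in the molecule can direct it. As a hemiacylal carbon it can invert through the open formyl acid, so it has to be set at the end by an external chiral agent, held in a stable derivative, and released without breaking a bond to C1. The aryl ester and the lactol do not tolerate hydroxide, alkoxide or amines on heating, and the C10 methyl ether has to outlast the removal of every other ether.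

The feature that opens the route is on ring B. The lactone carbonyl carbon (on C3a) and the lactol carbon (on C12b) are ortho neighbours, the carbonyl lies next to the C4 oxygen, and the position on the far side (C12a) can stay C–H until late. This is the pattern in which a 3-alkoxyaryne takes up an acyl and an alkyl group from a malonate.

## Retrosynthesis

**28 ⇒ 27 ⇒ 26.** The C1 stereocentre is traced back to racemic lactol 26 through the R acetate 27. Only the acetyl C–O bond is made and broken, never a bond to C1. An enzyme-mediated dynamic resolution is preferred to any earlier stereocontrol, because every earlier C1 derivative has to pass through acid or base that would scramble it. The forward steps need a lipase that accepts 26 and acetylates the R lactol, racemisation during the acylation, and no racemisation during deacetylation.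

**26 ⇒ 24.** Three groups are removed in one operation: the benzyl ether at C11–O, the isopropyl ether at C4–O and the methyl acetal at C1. Isopropyl is chosen at C4 because BCl3 cleaves it, with help from the lactone carbonyl, at a temperature where the C10 methyl ether is safe. The forward reaction must leave the ester, the lactone and the C10–OMe intact.

**24 ⇒ 23.** The C12a–O12 bond of the diaryl ether is cut, giving bromide 23 with a free ring A phenol; forward, this is an intramolecular Ullmann closure. Two neighbouring cuts were weighed and rejected: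
- Oxidative C–H/O–H coupling of the bromine-free depside would save a step. It needs a free phenol para to the coupling site, and the more electron-rich ring A would be oxidised first.
- Ether formation before the ester would have to join two di-ortho-substituted partners intermolecularly.

With the ester as tether the coupling is a seven-membered ring closure. The C4 oxygen para to bromine is an ether, so the aryl bromide is not deactivated as a phenoxide.

**23 ⇒ 18 + 22.** The ester C7–O6 bond is cut to give phenol 18 and salicylic acid 22. The cut is convergent and divides the molecule into two benzene rings of similar size. 18 has a single free hydroxyl, so no selectivity between ring B oxygens is asked of the esterification.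

**22 ⇒ 21 ⇒ 20 ⇒ 19.** The ring A acid comes from commercial aldehyde 19. The two methyl ethers nearest the formyl group are cleaved (20), the 3-oxygen is benzylated (21) and the aldehyde is oxidised. The forward chemistry has to tell the chelated 2-OH from the 3-OH, which the catechol dianion does.

**18 ⇒ 17 ⇒ 16 ⇒ 15 ⇒ 14.** The C–Br bond goes back to C–H: after debenzylation (17), C12a is the only open position and is ortho to the free hydroxyl. The lactone acetal 16 is cut at its ring C–O bond and, formally, at the lost carboxyl carbon. It comes from homophthalic diacid 15 by oxidative decarboxylation of the α-methoxy acid with capture by the aryl carboxylate, and 15 from diester 14. This carries the aldehyde oxidation level of C1 from the malonate, so no benzylic oxidation is needed later.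

**14 ⇒ 11 + 12 (key).** Two ring B bonds are cut at once: aryl–CH(OMe) (the future C12b–C1) and aryl–CO2Me (the future C3a–C3). What remains is aryne 13, made from silyl triflate 11, and dimethyl methoxymalonate 12. No stepwise acylation/alkylation would give two adjacent carbon substituents with this orientation on a ring already carrying three donors. The precursor is a pentasubstituted benzene with no carbon substituent other than methyl. The forward reaction must add the malonate carbon to the aryne carbon remote from the alkoxy group.

**11 ⇒ 9 ⇒ 6 ⇒ 5 ⇒ 3 ⇒ 2 ⇒ 1.** The triflate is placed on the carbon next to the isopropoxy group and silicon on the C–H side. This gives the same aryne 13 as the opposite arrangement, but phenol 5 then derives from salicylaldehyde 1, whose two hydroxyls differ in reactivity. The oxygen that later carries the ester is benzylated (2) and the oxygen that ends as the C4 phenol is isopropylated (3). A Dakin oxidation gives 5, and carbamate-directed ortho-silylation (6 → 9) fixes silicon at the only position ortho to the phenol oxygen.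

## Roads not taken

**Alternative 1:** The lactone ring would be closed last and asymmetrically, giving the bis-silylated R acetate A1 from the formyl 4-nitrophenyl ester A2. A chiral triazolylidene carbene would convert the activated ester into an acyl azolium, acetate would add reversibly to the neighbouring formyl group, and one enantiomer of the hemiacylal alkoxide would be acylated.
- Merits: C1 is set by a small-molecule catalyst in the bond-forming step and arrives as the configurationally stable acetate, with no question of an enzyme accepting a bulky substrate.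
- Weak points: A2 is the complete depsidone carrying a free aldehyde beside the diaryl ether and an activated ester wedged between that aldehyde and a silyloxy group. The carbene can also add to the aldehyde. The documented closures of this kind start from dialdehydes under oxidation rather than from an activated ester with external acetate. The silyl ethers then have to come off beside the acylal, and the final deacetylation is the same as in the chosen plan.
- Comparison: for the stereocentre alone this road is at least as good as steps 18 and 19 and probably more predictable. It says nothing about how ring B is assembled. The chosen plan sets against it that its key step builds the ring B pattern, and that its resolution works on lactol 26, which the route delivers anyway.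

**Alternative 2:** Ring A and the seven-membered ring would be formed together by heating the diene–ynoate A4. The aryloxy(silyloxy)(methoxy)butadiene on one ring B oxygen adds to the but-2-ynoate on the neighbouring oxygen, and DDQ aromatises the adduct to A3.
- Merits: the ether oxygen is in place from the start, so the crowded aryl C–O coupling of step 16 is avoided altogether, and one step places four substituents of ring A. In these respects it is better than the chosen plan.
- Weak points: A4 contains a silyl enol ether and an enol aryl ether in one diene and has to be made on a hindered catechol monoester. The ester must adopt its less favoured conformation for a seven-membered transition state. A3 has a CH2 in the lactone ring, so C1 still has to be oxidised at the end in the presence of two aryl methyl groups.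
- Comparison: the chosen plan sets against it individually precedented steps and a C1 carbon that is at the right oxidation level from the malonate onwards.

**Alternative 3:** Ring A would be formed on the ester by aldol closure and dehydration of the trioxooctanoate A6 to depside A5.
- Merits: it is biomimetic, avoids esterifying a hindered acid, and uses simple acyclic material.
- Weak points: A6 is an aryl ester of a tri-β-carbonyl acid and can lose the ring B phenol or cyclise in other modes (Claisen, pyrone). A5 still needs selective O-methylation. Its ring B has hydrogen and no handle at the ether position, and CH2 at C1. The two hardest problems, the crowded ether and the lactol, are therefore left for the end.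
- Comparison: ring A is not the bottleneck, since 22 takes three steps from 19, so the chosen plan loses little by buying ring A and gains by having solved ring B first.

Key step: step 7

Remark on the chemistry: C1 of 28 can epimerise by ring–chain tautomerism; it is assumed that this is slow without base at low temperature, so that 28 can be isolated with the configuration fixed in 27, and the R sense of the lipase is taken by analogy with smaller lactols and would be checked on 27.

## Route

Step 1
Reactants: 1 2,4-dihydroxy-3-methylbenzaldehyde
Product: 2 4-(benzyloxy)-2-hydroxy-3-methylbenzaldehyde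
Conditions: BnBr (1.05 equiv), NaHCO3, KI (cat.), MeCN, 70 °C
Reagents that add atoms: benzyl bromide BrCc1ccccc1
Why: Williamson ether synthesis; the 4-OH is the more acidic (para to the formyl group) and is not held in the hydrogen bond to the carbonyl oxygen, so a weak base alkylates it alone and leaves the 2-OH for a different group.

Step 2
Reactants: 2 4-(benzyloxy)-2-hydroxy-3-methylbenzaldehyde
Product: 3 4-(benzyloxy)-3-methyl-2-(propan-2-yloxy)benzaldehyde
Conditions: 2-bromopropane (3 equiv), K2CO3, DMF, 60 °C
Reagents that add atoms: 2-bromopropane CC(C)Br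
Why: Williamson alkylation of the remaining chelated phenol under stronger conditions; the isopropyl ether should survive organolithium, fluoride, hydroxide and hydrogenolysis and is later cleaved by BCl3 without loss of an aryl methyl ether.

Step 3
Reactants: 3 4-(benzyloxy)-3-methyl-2-(propan-2-yloxy)benzaldehyde
Product: 5 4-(benzyloxy)-3-methyl-2-(propan-2-yloxy)phenol, via aryl formate 4 (not isolated)
Conditions: mCPBA, CH2Cl2, 0 °C to rt; then K2CO3 (cat.), MeOH, rt
Reagents that add atoms: mCPBA OOC(=O)c1cccc(Cl)c1
Why: Baeyer–Villiger (Dakin-type) oxidation; the aryl group with ortho and para alkoxy donors migrates in preference to hydrogen, and mild methanolysis of formate 4 frees the phenol.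

Step 4
Reactants: 5 4-(benzyloxy)-3-methyl-2-(propan-2-yloxy)phenol
Product: 6 4-(benzyloxy)-3-methyl-2-(propan-2-yloxy)phenyl N-(propan-2-yl)carbamate
Conditions: i-PrNCO, Et3N (cat.), CH2Cl2, rt
Reagents that add atoms: isopropyl isocyanate CC(C)N=C=O
Why: Addition of the phenol to the isocyanate gives the secondary carbamate, which serves as a removable directing group for ortho-metalation.

Step 5
Reactants: 6 4-(benzyloxy)-3-methyl-2-(propan-2-yloxy)phenyl N-(propan-2-yl)carbamate
Product: 9 4-(benzyloxy)-3-methyl-2-(propan-2-yloxy)-6-(trimethylsilyl)phenyl N-(propan-2-yl)carbamate, via N-silyl carbamate 7 (not isolated), via doubly silylated carbamate 8 (not isolated)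
Conditions: TBSOTf, TMEDA, Et2O, 0 °C to rt; n-BuLi, TMEDA, −78 °C; TMSCl, −78 °C to rt; aq. NaHSO4
Reagents that add atoms: chlorotrimethylsilane C[Si](C)(C)Cl
Why: Directed ortho-metalation; N-silylation masks the carbamate N–H, the lithium base is guided to C6, the only position ortho to the carbamate, and TMSCl traps the metalated arene at −78 °C before an anionic Fries shift can occur; the N-silyl group is lost on acidic work-up.

Step 6
Reactants: 9 4-(benzyloxy)-3-methyl-2-(propan-2-yloxy)-6-(trimethylsilyl)phenyl N-(propan-2-yl)carbamate
Product: 11 4-(benzyloxy)-3-methyl-2-(propan-2-yloxy)-6-(trimethylsilyl)phenyl trifluoromethanesulfonate, via silylphenol 10 (not isolated)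
Conditions: DBU, Et2NH, MeCN, 40 °C; then PhNTf2, rt
Reagents that add atoms: N-phenylbis(trifluoromethanesulfonimide) O=S(=O)(N(c1ccccc1)S(=O)(=O)C(F)(F)F)C(F)(F)F
Why: Base-induced elimination cleaves the secondary carbamate to the phenoxide of 10 (the isocyanate is trapped by diethylamine), and PhNTf2 sulfonylates it in the same flask; this is the usual passage from ortho-silyl carbamates to silylaryl triflates.

Step 7
Reactants: 11 4-(benzyloxy)-3-methyl-2-(propan-2-yloxy)-6-(trimethylsilyl)phenyl trifluoromethanesulfonate; 12 dimethyl 2-methoxypropanedioate (dimethyl methoxymalonate)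
Product: 14 methyl 4-(benzyloxy)-6-(1,2-dimethoxy-2-oxoethyl)-3-methyl-2-(propan-2-yloxy)benzoate (racemic), via aryne 13 (not isolated)
Conditions: CsF (3 equiv), MeCN, 80 °C
Reagents that add atoms: none
Why: CsF removes the silyl group of 11 and the neighbouring triflate leaves, giving aryne 13, while the basic fluoride medium also deprotonates malonate 12. The malonate carbanion adds to the aryne carbon that has the C–H neighbour, remote from the isopropoxy group, because this puts the developing aryl anion beside the inductively withdrawing oxygen and is also the less hindered end. The aryl anion then attacks one ester carbonyl, and the four-membered alkoxide so formed breaks its bond to the former malonate carbon, releasing an ester enolate that is protonated; the net result is insertion of the aryne into a C–C bond of 12, with the aryl–CH(OMe) and aryl–CO2Me bonds formed ortho to each other. The closest known reaction is the fluoride-induced acyl-alkylation of arynes, 3-alkoxyarynes included, with malonates and β-ketoesters. No ring of the target is closed; the transient four-membered ring forms by 4-exo-trig attack and opens again. The CH(OMe) centre is formed racemic, which is of no consequence because it becomes the acetal carbon that is equilibrated and resolved at the end. The selectivity needed is regiochemical and is secured by the single alkoxy neighbour of the aryne; simple arylation by protonation of the aryl anion is held back by aprotic conditions and excess CsF.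

Step 8
Reactants: 14 methyl 4-(benzyloxy)-6-(1,2-dimethoxy-2-oxoethyl)-3-methyl-2-(propan-2-yloxy)benzoate
Product: 15 4-(benzyloxy)-6-[carboxy(methoxy)methyl]-3-methyl-2-(propan-2-yloxy)benzoic acid (racemic)
Conditions: KOH, DMSO/H2O, 90 °C; then aq. HCl
Reagents that add atoms: potassium hydroxide [K+].[OH-]
Why: Saponification; the aliphatic ester reacts readily, the di-ortho-substituted benzoate needs the hot aqueous DMSO medium, and the aryl ethers and the α-methoxy group are not affected.

Step 9
Reactants: 15 4-(benzyloxy)-6-[carboxy(methoxy)methyl]-3-methyl-2-(propan-2-yloxy)benzoic acid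
Product: 16 rac-5-(benzyloxy)-3-methoxy-6-methyl-7-(propan-2-yloxy)-2-benzofuran-1(3H)-one
Conditions: Pb(OAc)4 (1.2 equiv), pyridine, MeCN, 0 °C to rt
Reagents that add atoms: none
Why: Oxidative decarboxylation by tetravalent lead; the α-methoxy carboxylate loses CO2, the α-methoxybenzyl radical is oxidised to an oxocarbenium ion, and the neighbouring aryl carboxylate captures it in a 5-exo closure to the lactone acetal. Aryl carboxylic acids do not decarboxylate under these conditions, and the acetal carbon is formed racemic.

Step 10
Reactants: 16 rac-5-(benzyloxy)-3-methoxy-6-methyl-7-(propan-2-yloxy)-2-benzofuran-1(3H)-one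
Product: 17 rac-5-hydroxy-3-methoxy-6-methyl-7-(propan-2-yloxy)-2-benzofuran-1(3H)-one
Conditions: H2 (1 atm), Pd/C (10%), EtOAc, rt
Reagents that add atoms: none
Why: Hydrogenolysis of the aryl benzyl ether over palladium; under neutral conditions at room temperature the isopropyl ether and the lactone acetal are expected to stay.

Step 11
Reactants: 17 rac-5-hydroxy-3-methoxy-6-methyl-7-(propan-2-yloxy)-2-benzofuran-1(3H)-one
Product: 18 rac-4-bromo-5-hydroxy-3-methoxy-6-methyl-7-(propan-2-yloxy)-2-benzofuran-1(3H)-one
Conditions: NBS (1.0 equiv), MeCN, 0 °C, dark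
Reagents that add atoms: N-bromosuccinimide O=C1CCC(=O)N1Br
Why: Electrophilic aromatic bromination; C4 is the only free ring position, ortho to the free hydroxyl and para to the isopropoxy group, and polar conditions in the dark avoid radical attack on the aryl methyl group.

Step 12
Reactants: 19 2,3,4-trimethoxy-6-methylbenzaldehyde
Product: 20 2,3-dihydroxy-4-methoxy-6-methylbenzaldehyde
Conditions: BCl3 (3 equiv), CH2Cl2, 0 °C to rt; aq. work-up
Reagents that add atoms: none
Why: Lewis acid ether cleavage; BCl3 bound to the formyl oxygen removes the 2-methyl group, the aryloxyboron chloride so formed assists cleavage of the neighbouring 3-methyl ether through a cyclic borate, and the 4-methoxy group, which has no such assistance, stays.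

Step 13
Reactants: 20 2,3-dihydroxy-4-methoxy-6-methylbenzaldehyde
Product: 21 3-(benzyloxy)-2-hydroxy-4-methoxy-6-methylbenzaldehyde
Conditions: NaH (2.2 equiv), DMSO, rt; BnBr (1.0 equiv); aq. HCl
Reagents that add atoms: benzyl bromide BrCc1ccccc1
Why: Alkylation of the catechol dianion; the 2-oxide is delocalised into the formyl group, so the 3-oxide is the more nucleophilic site and takes the single equivalent of benzyl bromide.

Step 14
Reactants: 21 3-(benzyloxy)-2-hydroxy-4-methoxy-6-methylbenzaldehyde
Product: 22 3-(benzyloxy)-2-hydroxy-4-methoxy-6-methylbenzoic acid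
Conditions: NaClO2, NaH2PO4, 2-methylbut-2-ene, t-BuOH/THF/H2O, rt
Reagents that add atoms: sodium chlorite [Na+].[O-]Cl=O
Why: Pinnick oxidation of the aldehyde to the acid; 2-methylbut-2-ene traps the HOCl so that the electron-rich ring is not chlorinated.

Step 15
Reactants: 18 rac-4-bromo-5-hydroxy-3-methoxy-6-methyl-7-(propan-2-yloxy)-2-benzofuran-1(3H)-one; 22 3-(benzyloxy)-2-hydroxy-4-methoxy-6-methylbenzoic acid
Product: 23 rac-4-bromo-3-methoxy-6-methyl-1-oxo-7-(propan-2-yloxy)-1,3-dihydro-2-benzofuran-5-yl 3-(benzyloxy)-2-hydroxy-4-methoxy-6-methylbenzoate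
Conditions: DCC, DMAP (cat.), CH2Cl2/toluene, 0 °C to rt
Reagents that add atoms: none
Why: Carbodiimide (Steglich-type) esterification; 18 has a single free hydroxyl, made acidic by the ortho bromine and the para carbonyl, while the 2-OH of acid 22 is hydrogen-bonded and flanked on both sides and is expected not to compete.

Step 16
Reactants: 23 rac-4-bromo-3-methoxy-6-methyl-1-oxo-7-(propan-2-yloxy)-1,3-dihydro-2-benzofuran-5-yl 3-(benzyloxy)-2-hydroxy-4-methoxy-6-methylbenzoate
Product: 24 rac-11-(benzyloxy)-1,10-dimethoxy-5,8-dimethyl-4-(propan-2-yloxy)-1H-isobenzofuro[4,5-b][1,4]benzodioxepine-3,7-dione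
Conditions: CuI (0.3 equiv), N,N-dimethylglycine (0.6 equiv), Cs2CO3 (2 equiv), 1,4-dioxane, 90 °C, argon
Reagents that add atoms: none
Why: Intramolecular Ullmann diaryl ether synthesis with monovalent copper and an amino acid ligand; the ester holds the ring A phenoxide next to the C–Br bond and the seven-membered ring closes. The oxygen para to bromine is an ether and not a phenoxide, so the aryl bromide is not deactivated.

Step 17
Reactants: 24 rac-11-(benzyloxy)-1,10-dimethoxy-5,8-dimethyl-4-(propan-2-yloxy)-1H-isobenzofuro[4,5-b][1,4]benzodioxepine-3,7-dione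
Product: 26 rac-1,4,11-trihydroxy-10-methoxy-5,8-dimethyl-1H-isobenzofuro[4,5-b][1,4]benzodioxepine-3,7-dione, via chloro lactone 25 (not isolated)
Conditions: BCl3 (6 equiv), C6HMe5 (3 equiv), CH2Cl2, −78 to 0 °C; then THF/1 M HCl, rt to 40 °C
Reagents that add atoms: water O
Why: BCl3 cleaves the benzyl ether (cation trapped by pentamethylbenzene) and the isopropyl ether (assisted by the lactone carbonyl) at low temperature, where the aryl methyl ether is stable, and exchanges the acetal methoxy group for chloride (25). Aqueous acid then hydrolyses the chloride, or any acetal left, to the lactol.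

Step 18
Reactants: 26 rac-1,4,11-trihydroxy-10-methoxy-5,8-dimethyl-1H-isobenzofuro[4,5-b][1,4]benzodioxepine-3,7-dione
Product: 27 (1R)-4,11-dihydroxy-10-methoxy-5,8-dimethyl-3,7-dioxo-1,3-dihydroisobenzofuro[4,5-b][1,4]benzodioxepin-1-yl acetate
Conditions: immobilised Burkholderia cepacia lipase, vinyl acetate (5 equiv), Et3N (5 mol%), THF/toluene, 30 °C
Reagents that add atoms: vinyl acetate CC(=O)OC=C
Why: Lipase-catalysed dynamic kinetic resolution by acyl transfer, a reaction known for five-membered pseudo-acid lactols. The enantiomers of 26 interconvert through the open formyl acid, helped by the trace of amine, while the enzyme should acetylate the R lactol faster, so the active site of the lipase sets C1 and the acetate fixes it.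

Step 19
Reactants: 27 (1R)-4,11-dihydroxy-10-methoxy-5,8-dimethyl-3,7-dioxo-1,3-dihydroisobenzofuro[4,5-b][1,4]benzodioxepin-1-yl acetate
Product: 28 (1R)-1,4,11-trihydroxy-10-methoxy-5,8-dimethyl-1H-isobenzofuro[4,5-b][1,4]benzodioxepine-3,7-dione
Conditions: the same immobilised lipase, n-BuOH (5 equiv), MTBE/THF, 5 °C, no base
Reagents that add atoms: none
Why: Lipase-catalysed alcoholysis; by microscopic reversibility the enzyme that forms the R acetate also cleaves it, attack is at the acetyl carbonyl so no bond to C1 is broken and the configuration is retained. Cold, base-free conditions slow ring–chain epimerisation of 28.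

## Compound list

1 | 2,4-dihydroxy-3-methylbenzaldehyde | Cc1c(O)ccc(C=O)c1O | starting material
2 | 4-(benzyloxy)-2-hydroxy-3-methylbenzaldehyde | Cc1c(OCc2ccccc2)ccc(C=O)c1O | intermediate
3 | 4-(benzyloxy)-3-methyl-2-(propan-2-yloxy)benzaldehyde | Cc1c(OCc2ccccc2)ccc(C=O)c1OC(C)C | intermediate
4 | 4-(benzyloxy)-3-methyl-2-(propan-2-yloxy)phenyl formate (not isolated) | Cc1c(OCc2ccccc2)ccc(OC=O)c1OC(C)C | intermediate
5 | 4-(benzyloxy)-3-methyl-2-(propan-2-yloxy)phenol | Cc1c(OCc2ccccc2)ccc(O)c1OC(C)C | intermediate
6 | 4-(benzyloxy)-3-methyl-2-(propan-2-yloxy)phenyl N-(propan-2-yl)carbamate | Cc1c(OCc2ccccc2)ccc(OC(=O)NC(C)C)c1OC(C)C | intermediate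
7 | 4-(benzyloxy)-3-methyl-2-(propan-2-yloxy)phenyl N-(tert-butyldimethylsilyl)-N-(propan-2-yl)carbamate (not isolated) | Cc1c(OCc2ccccc2)ccc(OC(=O)N(C(C)C)[Si](C)(C)C(C)(C)C)c1OC(C)C | intermediate
8 | 4-(benzyloxy)-3-methyl-2-(propan-2-yloxy)-6-(trimethylsilyl)phenyl N-(tert-butyldimethylsilyl)-N-(propan-2-yl)carbamate (not isolated) | Cc1c(OCc2ccccc2)cc([Si](C)(C)C)c(OC(=O)N(C(C)C)[Si](C)(C)C(C)(C)C)c1OC(C)C | intermediate
9 | 4-(benzyloxy)-3-methyl-2-(propan-2-yloxy)-6-(trimethylsilyl)phenyl N-(propan-2-yl)carbamate | Cc1c(OCc2ccccc2)cc([Si](C)(C)C)c(OC(=O)NC(C)C)c1OC(C)C | intermediate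
10 | 4-(benzyloxy)-3-methyl-2-(propan-2-yloxy)-6-(trimethylsilyl)phenol (not isolated) | Cc1c(OCc2ccccc2)cc([Si](C)(C)C)c(O)c1OC(C)C | intermediate
11 | 4-(benzyloxy)-3-methyl-2-(propan-2-yloxy)-6-(trimethylsilyl)phenyl trifluoromethanesulfonate | Cc1c(OCc2ccccc2)cc([Si](C)(C)C)c(OS(=O)(=O)C(F)(F)F)c1OC(C)C | intermediate
12 | dimethyl 2-methoxypropanedioate (dimethyl methoxymalonate) | COC(C(=O)OC)C(=O)OC | starting material
13 | 5-(benzyloxy)-4-methyl-3-(propan-2-yloxy)-1,2-didehydrobenzene (aryne, not isolated) | CC(C)OC1=C(C)C(OCc2ccccc2)=CC#C1 | intermediate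
14 | methyl 4-(benzyloxy)-6-(1,2-dimethoxy-2-oxoethyl)-3-methyl-2-(propan-2-yloxy)benzoate (racemic) | COC(=O)C(OC)c1cc(OCc2ccccc2)c(C)c(OC(C)C)c1C(=O)OC | intermediate
15 | 4-(benzyloxy)-6-[carboxy(methoxy)methyl]-3-methyl-2-(propan-2-yloxy)benzoic acid (racemic) | COC(C(=O)O)c1cc(OCc2ccccc2)c(C)c(OC(C)C)c1C(=O)O | intermediate
16 | rac-5-(benzyloxy)-3-methoxy-6-methyl-7-(propan-2-yloxy)-2-benzofuran-1(3H)-one | COC1OC(=O)c2c1cc(OCc1ccccc1)c(C)c2OC(C)C | intermediate
17 | rac-5-hydroxy-3-methoxy-6-methyl-7-(propan-2-yloxy)-2-benzofuran-1(3H)-one | COC1OC(=O)c2c1cc(O)c(C)c2OC(C)C | intermediate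
18 | rac-4-bromo-5-hydroxy-3-methoxy-6-methyl-7-(propan-2-yloxy)-2-benzofuran-1(3H)-one | COC1OC(=O)c2c1c(Br)c(O)c(C)c2OC(C)C | intermediate
19 | 2,3,4-trimethoxy-6-methylbenzaldehyde | COc1cc(C)c(C=O)c(OC)c1OC | starting material
20 | 2,3-dihydroxy-4-methoxy-6-methylbenzaldehyde | COc1cc(C)c(C=O)c(O)c1O | intermediate
21 | 3-(benzyloxy)-2-hydroxy-4-methoxy-6-methylbenzaldehyde | COc1cc(C)c(C=O)c(O)c1OCc1ccccc1 | intermediate
22 | 3-(benzyloxy)-2-hydroxy-4-methoxy-6-methylbenzoic acid | COc1cc(C)c(C(=O)O)c(O)c1OCc1ccccc1 | intermediate
23 | rac-4-bromo-3-methoxy-6-methyl-1-oxo-7-(propan-2-yloxy)-1,3-dihydro-2-benzofuran-5-yl 3-(benzyloxy)-2-hydroxy-4-methoxy-6-methylbenzoate | COc1cc(C)c(C(=O)Oc2c(C)c(OC(C)C)c3c(c2Br)C(OC)OC3=O)c(O)c1OCc1ccccc1 | intermediate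
24 | rac-11-(benzyloxy)-1,10-dimethoxy-5,8-dimethyl-4-(propan-2-yloxy)-1H-isobenzofuro[4,5-b][1,4]benzodioxepine-3,7-dione | COc1cc(C)c2c(c1OCc1ccccc1)Oc1c(c(C)c(OC(C)C)c3c1C(OC)OC3=O)OC2=O | intermediate
25 | rac-1-chloro-4,11-dihydroxy-10-methoxy-5,8-dimethyl-1H-isobenzofuro[4,5-b][1,4]benzodioxepine-3,7-dione (not isolated; shown with free phenols) | COc1cc(C)c2c(c1O)Oc1c(c(C)c(O)c3c1C(Cl)OC3=O)OC2=O | intermediate
26 | rac-1,4,11-trihydroxy-10-methoxy-5,8-dimethyl-1H-isobenzofuro[4,5-b][1,4]benzodioxepine-3,7-dione | COc1cc(C)c2c(c1O)Oc1c(c(C)c(O)c3c1C(O)OC3=O)OC2=O | intermediate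
27 | (1R)-4,11-dihydroxy-10-methoxy-5,8-dimethyl-3,7-dioxo-1,3-dihydroisobenzofuro[4,5-b][1,4]benzodioxepin-1-yl acetate | COc1cc(C)c2c(c1O)Oc1c(c(C)c(O)c3c1[C@H](OC(C)=O)OC3=O)OC2=O | intermediate
28 | (1R)-1,4,11-trihydroxy-10-methoxy-5,8-dimethyl-1H-isobenzofuro[4,5-b][1,4]benzodioxepine-3,7-dione | COc1cc(C)c2c(c1O)Oc1c(c(C)c(O)c3c1[C@H](O)OC3=O)OC2=O | target

## Step count and least certain steps

Total: 19 steps. Longest linear sequence: 16 steps (steps 1–11, then 15–19); the ring A branch (steps 12–14) joins at step 15.

**Key step (step 7).** The likeliest failure is that the aryl anion is protonated before it closes onto the rather unreactive ester carbonyl, which would give plain arylation of the hindered tertiary malonate. The fallback separates the insertion from the introduction of the methoxy group. It sets out from 11, which under the same fluoride conditions with unsubstituted dimethyl malonate should give the homophthalate diester methyl 4-(benzyloxy)-6-(2-methoxy-2-oxoethyl)-3-methyl-2-(propan-2-yloxy)benzoate F1. Its benzylic ester enolate (KN(SiMe3)2, THF, −78 °C) is hydroxylated with 2-(benzenesulfonyl)-3-phenyloxaziridine to the α-hydroxy ester methyl 4-(benzyloxy)-6-(1-hydroxy-2-methoxy-2-oxoethyl)-3-methyl-2-(propan-2-yloxy)benzoate F2. O-methylation (MeI, Ag2O) comes back to the route at 14.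

**Step 16.** Insertion of copper into a C–Br bond flanked by an acyloxy group and the acetal-bearing carbon may be slow, so that loss of bromine by protonation or base-induced cleavage of the aryl ester takes over. The fallback changes the coupling from halide displacement to oxidative arylation of the phenol. It sets out from 23, which is converted (B2pin2, Pd(dppf)Cl2, KOAc, dioxane, 80 °C) into the pinacol boronate 3-methoxy-6-methyl-1-oxo-7-(propan-2-yloxy)-4-(4,4,5,5-tetramethyl-1,3,2-dioxaborolan-2-yl)-1,3-dihydro-2-benzofuran-5-yl 3-(benzyloxy)-2-hydroxy-4-methoxy-6-methylbenzoate F3. A Chan–Lam closure with divalent copper (Cu(OAc)2, pyridine, 4 Å molecular sieves, CH2Cl2, air, rt) returns to 24.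

**Step 18, with step 19.** The lipase may not accept a lactol whose hydroxyl lies beside the diaryl ether, or may show the wrong or a poor enantiopreference, and 28 may lose configuration during deacetylation if traces of base remain. The fallback replaces the enzymatic resolution by a physical one. It sets out from 26, which with Ac2O and pyridine should give the racemic triacetate 10-methoxy-5,8-dimethyl-3,7-dioxo-1,3-dihydroisobenzofuro[4,5-b][1,4]benzodioxepine-1,4,11-triyl triacetate F4. Chromatography on a chiral stationary phase separates the R triacetate F5 from the S triacetate F6. F5 is deacetylated at all three positions by pig liver esterase (phosphate buffer pH 6.5, acetone, 5 °C), with attack at the acyl carbons only, and returns to the route at 28. F6 is hydrolysed in the same way and re-enters as 26 after equilibration.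

**Step 15.** Two hindered partners meet, so slow acylation with rearrangement of the activated acid to the N-acylurea, or self-condensation through the 2-OH of 22, is possible. The fallback masks that hydroxyl and activates the carboxyl in one group. It sets out from 22, which with acetone, trifluoroacetic anhydride and trifluoroacetic acid gives the acetonide 8-(benzyloxy)-7-methoxy-2,2,5-trimethyl-4H-1,3-benzodioxin-4-one F7. Addition of the sodium phenoxide of 18 (NaH, THF, 60 °C) opens the dioxinone with loss of acetone and returns to 23.

**Step 9.** Acetate may capture the oxocarbenium ion in place of the aryl carboxylate, or the tetravalent lead reagent may attack the electron-rich ring. The fallback is electrochemical and takes two stages. It sets out from 15, which on anodic decarboxylation in methanol (Hofer–Moest conditions, graphite anode, NaOMe cat.) should give the dimethyl acetal 4-(benzyloxy)-6-(dimethoxymethyl)-3-methyl-2-(propan-2-yloxy)benzoic acid F8. Acid (TsOH cat., toluene) closes it with loss of methanol and returns to 16.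

**Step 5.** Metalation next to the benzyloxy group or at its benzylic CH2 could compete with the carbamate-directed pathway. The fallback installs silicon through a halogen. It sets out from 5, which is brominated ortho to the hydroxyl (NBS, i-Pr2NH cat., CH2Cl2, 0 °C) to 4-(benzyloxy)-6-bromo-3-methyl-2-(propan-2-yloxy)phenol F9 and silylated on oxygen (hexamethyldisilazane, THF, reflux) to [4-(benzyloxy)-6-bromo-3-methyl-2-(propan-2-yloxy)phenoxy]trimethylsilane F10. n-BuLi (THF, −78 °C) effects bromine–lithium exchange, the silyl group shifts from oxygen to carbon (retro-Brook) to give the lithium salt of 10, and Tf2O returns to the route at 11.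

## Further compounds

F1 | step 7 | methyl 4-(benzyloxy)-6-(2-methoxy-2-oxoethyl)-3-methyl-2-(propan-2-yloxy)benzoate | COC(=O)Cc1cc(OCc2ccccc2)c(C)c(OC(C)C)c1C(=O)OC
F2 | step 7 | methyl 4-(benzyloxy)-6-(1-hydroxy-2-methoxy-2-oxoethyl)-3-methyl-2-(propan-2-yloxy)benzoate (racemic) | COC(=O)C(O)c1cc(OCc2ccccc2)c(C)c(OC(C)C)c1C(=O)OC
F3 | step 16 | rac-3-methoxy-6-methyl-1-oxo-7-(propan-2-yloxy)-4-(4,4,5,5-tetramethyl-1,3,2-dioxaborolan-2-yl)-1,3-dihydro-2-benzofuran-5-yl 3-(benzyloxy)-2-hydroxy-4-methoxy-6-methylbenzoate | COc1cc(C)c(C(=O)Oc2c(C)c(OC(C)C)c3c(c2B2OC(C)(C)C(C)(C)O2)C(OC)OC3=O)c(O)c1OCc1ccccc1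
F4 | step 18 | rac-10-methoxy-5,8-dimethyl-3,7-dioxo-1,3-dihydroisobenzofuro[4,5-b][1,4]benzodioxepine-1,4,11-triyl triacetate | COc1cc(C)c2c(c1OC(C)=O)Oc1c(c(C)c(OC(C)=O)c3c1C(OC(C)=O)OC3=O)OC2=O
F5 | step 18 | (1R)-10-methoxy-5,8-dimethyl-3,7-dioxo-1,3-dihydroisobenzofuro[4,5-b][1,4]benzodioxepine-1,4,11-triyl triacetate | COc1cc(C)c2c(c1OC(C)=O)Oc1c(c(C)c(OC(C)=O)c3c1[C@H](OC(C)=O)OC3=O)OC2=O
F6 | step 18 | (1S)-10-methoxy-5,8-dimethyl-3,7-dioxo-1,3-dihydroisobenzofuro[4,5-b][1,4]benzodioxepine-1,4,11-triyl triacetate | COc1cc(C)c2c(c1OC(C)=O)Oc1c(c(C)c(OC(C)=O)c3c1[C@@H](OC(C)=O)OC3=O)OC2=O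
F7 | step 15 | 8-(benzyloxy)-7-methoxy-2,2,5-trimethyl-4H-1,3-benzodioxin-4-one | COc1cc(C)c2c(c1OCc1ccccc1)OC(C)(C)OC2=O
F8 | step 9 | 4-(benzyloxy)-6-(dimethoxymethyl)-3-methyl-2-(propan-2-yloxy)benzoic acid | COC(OC)c1cc(OCc2ccccc2)c(C)c(OC(C)C)c1C(=O)O
F9 | step 5 | 4-(benzyloxy)-6-bromo-3-methyl-2-(propan-2-yloxy)phenol | Cc1c(OCc2ccccc2)cc(Br)c(O)c1OC(C)C
F10 | step 5 | [4-(benzyloxy)-6-bromo-3-methyl-2-(propan-2-yloxy)phenoxy]trimethylsilane | Cc1c(OCc2ccccc2)cc(Br)c(O[Si](C)(C)C)c1OC(C)C
A1 | alternative 1 | (1R)-10-methoxy-5,8-dimethyl-3,7-dioxo-4,11-bis[(triisopropylsilyl)oxy]-1,3-dihydroisobenzofuro[4,5-b][1,4]benzodioxepin-1-yl acetate | COc1cc(C)c2c(c1O[Si](C(C)C)(C(C)C)C(C)C)Oc1c(c(C)c(O[Si](C(C)C)(C(C)C)C(C)C)c3c1[C@H](OC(C)=O)OC3=O)OC2=O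
A2 | alternative 1 | depsidone with ring B carrying CHO beside the ether carbon and a 4-nitrophenyl ester next to it, both phenols as triisopropylsilyl ethers | COc1cc(C)c2c(c1O[Si](C(C)C)(C(C)C)C(C)C)Oc1c(c(C)c(O[Si](C(C)C)(C(C)C)C(C)C)c(C(=O)Oc3ccc(cc3)[N+](=O)[O-])c1C=O)OC2=O
A3 | alternative 2 | 4-(benzyloxy)-11-[(tert-butyldimethylsilyl)oxy]-10-methoxy-5,8-dimethyl-1H-isobenzofuro[4,5-b][1,4]benzodioxepine-3,7-dione | COc1cc(C)c2c(c1O[Si](C)(C)C(C)(C)C)Oc1c(c(C)c(OCc3ccccc3)c3c1COC3=O)OC2=O
A4 | alternative 2 | 7-(benzyloxy)-4-{[2-(tert-butyldimethylsilyloxy)-3-methoxybuta-1,3-dien-1-yl]oxy}-6-methyl-1-oxo-1,3-dihydro-2-benzofuran-5-yl but-2-ynoate | CC#CC(=O)Oc1c(C)c(OCc2ccccc2)c2c(c1OC=C(O[Si](C)(C)C(C)(C)C)C(OC)=C)COC2=O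
A5 | alternative 3 | 7-(benzyloxy)-6-methyl-1-oxo-1,3-dihydro-2-benzofuran-5-yl 3-(benzyloxy)-2,4-dihydroxy-6-methylbenzoate | Cc1cc(O)c(OCc2ccccc2)c(O)c1C(=O)Oc1cc2COC(=O)c2c(OCc2ccccc2)c1C
A6 | alternative 3 | 7-(benzyloxy)-6-methyl-1-oxo-1,3-dihydro-2-benzofuran-5-yl 4-(benzyloxy)-3,5,7-trioxooctanoate | CC(=O)CC(=O)C(OCc1ccccc1)C(=O)CC(=O)Oc1cc2COC(=O)c2c(OCc2ccccc2)c1C
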